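**Minutes.** A small charge opened the meeting: the autumn run at [starting material] = 0.67 M was set beside the dawn run at 1.5 M, to judge the flask at 1.0 M, with the gas phase held in each.

in all of them: gas phase 110 mM (held)

| charge | starting material | remark | time |
|---|---|---|---|
| autumn | 0.67 M | run made earlier |  |
| dawn | 1.5 M | run made earlier |  |
| flask | 1.0 M |  | 5.0 min |

| run | time / min | starting material / % | target / % | side product / % |
|---|---|---|---|---|
| autumn | 1.00 | 67.0 | 14.8 | 17.8 |
| autumn | 2.00 | 46.6 | 21.7 | 32.1 |
| autumn | 3.00 | 37.5 | 23.6 | 41.2 |
| autumn | 4.00 | 29.0 | 24.2 | 47.3 |
| dawn | 1.00 | 71.9 | 11.7 | 18.1 |
| dawn | 2.00 | 51.1 | 18.6 | 31.8 |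
| dawn | 3.00 | 37.7 | 22.7 | 39.3 |
| dawn | 4.00 | 28.4 | 23.1 | 49.2 |

(standard deviation of a reading: 1 percentage point)

- at the start none of the gas phase is in solution
- the reaction counts as stopped when no species that holds the starting material changes by six tenths of a point or more over the second half of the time

- why nothing more happens at 5.0 min, or that something still does (forward and back rates have come level / all of the starting material has reacted / it is still moving)
- share of the starting material used up at 5.0 min
- target at 5.0 min, in percent of the starting material charged
- side product at 5.0 min, in percent of the starting material charged

I proposed following one molecule of starting material and asking its chance, minute by minute, of becoming side product. Dividing the side product at the last reading by the area under the starting-material curve gave 0.219 min⁻¹ for autumn and 0.219 min⁻¹ for dawn, level within reading. I carried their mean, 0.219 min⁻¹, as the leak rate, side product made divided by the area under the starting-material curve against time, a first-order rate constant.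

Letting starting material fall once more by its last ratio gave me 21.9% in the flask at 5.0 min. The leak rate then put side product there at 53.8%.

The forecaster held: it is still moving, conversion 79%, target 23.3%, side product 55.7%. The stated ground was starting material “still falling by about 7 points per minute, with no sign of levelling”. My side product stood lower; the ending went undisputed.

The flask gave: it is still moving, conversion 76.1%, target 22.3%, side product 53.9%.

    gas phase ⇌ dissolved gas, rate k1*(csat - [dissolved gas]) (kL = 0.0702 s⁻¹)
    starting material + dissolved gas ⇌ target (K = 6.90 M⁻¹, k = 0.0525 M⁻¹ s⁻¹)
    starting material → side product (k = 0.00374 s⁻¹)

At 5.0 min in the flask, the forward step to target alone gives starting material a half-life of 1.9 min, shorter than the 3.17 min that the leak rate read from the runs gives. Yet on that step in the flask backward turnover stands at 65% of forward, and net turnover to target up to 5.0 min is 22.3% of the charge against 53.9% side product. Left until 12 min, starting material in that flask falls to 10.4%; the leak rate on the logarithmic mean of 23.9% and that value gives 78.8% side product, and the flask holds 78.8%.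

The numbers in the tables come from a simulation with constants of no real substance, and the scatter is random.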